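**Plan**
- Retrosynthesis: the only skeletal cut is at the central Ar–CH2–Ar' bridge. Undoing both aryl–CH2 bonds gives the isobutyryl monomer, the isovaleryl monomer and a one-carbon iminium salt.
- Enabling feature: in both benzene rings the bridge carbon sits on a ring carbon flanked by two phenolic C–OH groups. The isobutyryl ring plus CH2 is therefore a latent ortho-quinone methide (exocyclic C=CH2 conjugated to a ring C=O). The single unsubstituted ring CH of the isovaleryl monomer, lying between its two OH groups, is the matching carbon nucleophile.
- Each monomer is cut further at the aryl–acyl bond and at the hindered O–CH3 bond, leading back to 2-methylphloroglucinol and an acid chloride.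
- Forward: no ring is built. In two parallel four-step arms the triol is C-acylated, the 4- and 6-OH are masked as MOM ethers, the chelated 2-OH is methylated and the MOM helpers are removed. The three components are then merged in one flask, with CH2 attached first to the isobutyryl ring and then to the isovaleryl ring.
- Stereochemistry: the target has no stereocentre, so none has to be set.

Key step: step 9

Remark: the SMILES holds no stereocentre and no resolvable axis, so the compound is treated as achiral and the single-enantiomer demand is met trivially. Ring locants below count the acyl-bearing carbon as C1 (C2 O-methyl site, C3 methyl, C4 OH, C5 free CH or bridge site, C6 OH).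

**Step 1**
Reactants: 1 2-methylphloroglucinol; 2 isobutyryl chloride
Product: 3 1-(2,4,6-trihydroxy-3-methylphenyl)-2-methylpropan-1-one
Conditions: AlCl3 (4 equiv), CH2Cl2/MeNO2, 0 °C → 40 °C; ice/1 M HCl
Reagents that add atoms: none
Why: Friedel–Crafts acylation of a phloroglucinol (O-acylation and Fries shift converge on the same ketone under AlCl3) should give a single mono-ketone, because the two free ring carbons of 1 are related by symmetry and the chelated acyl group deactivates the ring towards a second acylation.

**Step 2**
Reactants: 3 1-(2,4,6-trihydroxy-3-methylphenyl)-2-methylpropan-1-one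
Product: 4 1-[2-hydroxy-4,6-bis(methoxymethoxy)-3-methylphenyl]-2-methylpropan-1-one
Conditions: MOMCl (2.2 equiv), iPr2NEt (3 equiv), CH2Cl2, 0 °C → rt
Reagents that add atoms: chloromethyl methyl ether (MOMCl), COCCl
Why: Selective phenol O-alkylation (MOM ether formation) should take the most acidic 4-OH (para to C=O) and the sterically open 6-OH, while the 2-OH, wedged between the 3-methyl and the acyl group and held in the C=O hydrogen bond, stays free, which is the known partial-alkylation pattern of C-methylphloroacylphenones.

**Step 3**
Reactants: 4 1-[2-hydroxy-4,6-bis(methoxymethoxy)-3-methylphenyl]-2-methylpropan-1-one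
Product: 5 1-[2-methoxy-4,6-bis(methoxymethoxy)-3-methylphenyl]-2-methylpropan-1-one
Conditions: MeI (3 equiv), K2CO3 (3 equiv), DMF, 40 °C
Reagents that add atoms: iodomethane (MeI), CI
Why: Williamson ether synthesis on the one remaining phenol, for which carbonate in a dipolar aprotic solvent breaks the chelate but is too weak to enolise the hindered aryl ketone, and the MOM acetals are inert to base.

**Step 4**
Reactants: 5 1-[2-methoxy-4,6-bis(methoxymethoxy)-3-methylphenyl]-2-methylpropan-1-one
Product: 6 1-(4,6-dihydroxy-2-methoxy-3-methylphenyl)-2-methylpropan-1-one (isobutyryl monomer)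
Conditions: cat. conc. HCl, MeOH (dilute), 50 °C
Reagents that add atoms: none
Why: Acid-catalysed transacetalisation of the two MOM acetals to methanol should free the 4- and 6-OH, with the aryl methyl ether and the ketone untouched and the C1 unit carried off as its dimethyl acetal in the large excess of methanol instead of attacking the free C5.

**Step 5**
Reactants: 1 2-methylphloroglucinol; 7 isovaleryl chloride (3-methylbutanoyl chloride)
Product: 8 1-(2,4,6-trihydroxy-3-methylphenyl)-3-methylbutan-1-one
Conditions: AlCl3 (4 equiv), CH2Cl2/MeNO2, 0 °C → 40 °C; ice/1 M HCl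
Reagents that add atoms: none
Why: Friedel–Crafts acylation as in step 1, again giving one regioisomer because of the symmetry of 1 and stopping at the mono-ketone because of ring deactivation.

**Step 6**
Reactants: 8 1-(2,4,6-trihydroxy-3-methylphenyl)-3-methylbutan-1-one
Product: 9 1-[2-hydroxy-4,6-bis(methoxymethoxy)-3-methylphenyl]-3-methylbutan-1-one
Conditions: MOMCl (2.2 equiv), iPr2NEt (3 equiv), CH2Cl2, 0 °C → rt
Reagents that add atoms: chloromethyl methyl ether (MOMCl), COCCl
Why: Selective MOM ether formation as in step 2, the hindered and chelated 2-OH next to the 3-methyl group being the one that is left free.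

**Step 7**
Reactants: 9 1-[2-hydroxy-4,6-bis(methoxymethoxy)-3-methylphenyl]-3-methylbutan-1-one
Product: 10 1-[2-methoxy-4,6-bis(methoxymethoxy)-3-methylphenyl]-3-methylbutan-1-one
Conditions: MeI (3 equiv), K2CO3 (3 equiv), DMF, 40 °C
Reagents that add atoms: iodomethane (MeI), CI
Why: Williamson ether synthesis on the only free phenol, with a base too weak to deprotonate the α-CH2 of the aryl ketone to any useful extent.

**Step 8**
Reactants: 10 1-[2-methoxy-4,6-bis(methoxymethoxy)-3-methylphenyl]-3-methylbutan-1-one
Product: 11 1-(4,6-dihydroxy-2-methoxy-3-methylphenyl)-3-methylbutan-1-one (isovaleryl monomer)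
Conditions: cat. conc. HCl, MeOH (dilute), 50 °C
Reagents that add atoms: none
Why: Acid-catalysed MOM acetal cleavage by transacetalisation to methanol as in step 4, leaving methyl ether and ketone intact.

**Step 9**
Reactants: 6 isobutyryl monomer; 12 N,N-dimethylmethyleneiminium iodide (Eschenmoser's salt); 11 isovaleryl monomer
Product: 15 target 1-[3-[[2,6-dihydroxy-4-methoxy-3-methyl-5-(2-methylpropanoyl)phenyl]methyl]-2,4-dihydroxy-6-methoxy-5-methylphenyl]-3-methylbutan-1-one, via Mannich base 13 (not isolated), via ortho-quinone methide 14 (not isolated)
Conditions: 6, 12 (1.0 equiv), MeCN, 0 °C → rt; then 11 (1.1 equiv), NaOAc (1.5 equiv), 70 °C, N2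
Reagents that add atoms: none
Why: This is a three-component Mannich/ortho-quinone-methide arylation, the established type of access to unsymmetrical methylene-bis-phloroglucinols, in which iminium 12 attacks the only unsubstituted carbon of 6 (C5, between the 4- and 6-OH) in an aromatic Mannich reaction and the amine stays locked as its hydroiodide until 6 is used up. Acetate then frees base 13, whose hydrogen-bonded phenol/amine pair expels Me2NH on warming (1,4-elimination) to give ortho-quinone methide 14, and the free C5 carbon of 11 adds to the exocyclic CH2 in a vinylogous Michael (Friedel–Crafts-type) addition, after which both rings rearomatise by tautomerisation. No ring is closed and no stereocentre is formed. The step needs cross-coupling over homo-coupling, which is secured by the order of addition and the 1:1 ratio of 6 to 12, by the fact that 13 and 14 have no free ring carbon and cannot act as C-nucleophiles while 11 has exactly one, and by product 15 being hexasubstituted in both rings so that chain growth stops. O-attack, or ipso attack at the methyl-bearing C3 of 11, gives only adducts that revert to 14, so the rearomatised C–C product is the thermodynamic sink. The acetate/dimethylammonium buffer keeps the medium near neutral, which holds back base-induced retro-Michael scrambling of the bridge (rottlerone-type change).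

**Compound list**
1 | 2-methylphloroglucinol (2-methylbenzene-1,3,5-triol) | Cc1c(O)cc(O)cc1O | starting material
2 | isobutyryl chloride | CC(C)C(=O)Cl | starting material
3 | 1-(2,4,6-trihydroxy-3-methylphenyl)-2-methylpropan-1-one | CC(C)C(=O)c1c(O)cc(O)c(C)c1O | intermediate
4 | 1-[2-hydroxy-4,6-bis(methoxymethoxy)-3-methylphenyl]-2-methylpropan-1-one | CC(C)C(=O)c1c(O)c(C)c(OCOC)cc1OCOC | intermediate
5 | 1-[2-methoxy-4,6-bis(methoxymethoxy)-3-methylphenyl]-2-methylpropan-1-one | CC(C)C(=O)c1c(OC)c(C)c(OCOC)cc1OCOC | intermediate
6 | 1-(4,6-dihydroxy-2-methoxy-3-methylphenyl)-2-methylpropan-1-one | CC(C)C(=O)c1c(OC)c(C)c(O)cc1O | intermediate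
7 | isovaleryl chloride (3-methylbutanoyl chloride) | CC(C)CC(=O)Cl | starting material
8 | 1-(2,4,6-trihydroxy-3-methylphenyl)-3-methylbutan-1-one | CC(C)CC(=O)c1c(O)cc(O)c(C)c1O | intermediate
9 | 1-[2-hydroxy-4,6-bis(methoxymethoxy)-3-methylphenyl]-3-methylbutan-1-one | CC(C)CC(=O)c1c(O)c(C)c(OCOC)cc1OCOC | intermediate
10 | 1-[2-methoxy-4,6-bis(methoxymethoxy)-3-methylphenyl]-3-methylbutan-1-one | CC(C)CC(=O)c1c(OC)c(C)c(OCOC)cc1OCOC | intermediate
11 | 1-(4,6-dihydroxy-2-methoxy-3-methylphenyl)-3-methylbutan-1-one | CC(C)CC(=O)c1c(OC)c(C)c(O)cc1O | intermediate
12 | N,N-dimethylmethyleneiminium iodide (Eschenmoser's salt) | C=[N+](C)C.[I-] | starting material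
13 | 1-[3-[(dimethylamino)methyl]-2,4-dihydroxy-6-methoxy-5-methylphenyl]-2-methylpropan-1-one (Mannich base, formed as hydroiodide, shown as free base) | CC(C)C(=O)c1c(OC)c(C)c(O)c(CN(C)C)c1O | intermediate
14 | 3-hydroxy-5-methoxy-6-methyl-2-methylidene-4-(2-methylpropanoyl)cyclohexa-3,5-dien-1-one (ortho-quinone methide) | C=C1C(=O)C(C)=C(OC)C(C(=O)C(C)C)=C1O | intermediate
15 | 1-[3-[[2,6-dihydroxy-4-methoxy-3-methyl-5-(2-methylpropanoyl)phenyl]methyl]-2,4-dihydroxy-6-methoxy-5-methylphenyl]-3-methylbutan-1-one (CNP0265841.0) | COc1c(C)c(O)c(Cc2c(O)c(C)c(OC)c(C(=O)C(C)C)c2O)c(O)c1C(=O)CC(C)C | target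

Total step count: 9. Longest linear sequence: 5 (steps 1–4 then 9, or steps 5–8 then 9).

**Steps most likely to fail**

**1. Step 9.**
- Risk: incomplete aminomethylation would leave monomer that intercepts the quinone methide. Amine and heat could also reopen the new bridge by retro-Michael cleavage (rottlerone-type change). Both processes erode cross-selectivity towards symmetrical dimers.
- Fallback: it sets out from 6 and comes back at 15. 6 would be aminomethylated with 12 as before, but Mannich base 13 would be isolated and heated with sodium p-toluenesulfinate in aqueous acetic acid. This exchanges the amine for a sulfonyl group by elimination–addition and gives the crystalline, storable sulfone 1-[2,4-dihydroxy-6-methoxy-5-methyl-3-[(4-methylphenyl)sulfonylmethyl]phenyl]-2-methylpropan-1-one F1, which can be freed of all 6 by recrystallisation.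
- F1 and 11 would then be stirred with NaHCO3 in MeCN/water at room temperature. 2-(Sulfonylmethyl)phenols release their quinone methide (here 14) under such mild base, the sulfinate is not basic enough to trigger the retro-reaction, and the low temperature keeps the bridge of 15 intact.

**2. Step 2.**
- Risk: poor site selectivity between the two ortho hydroxyls, since the carbonyl chelate can swing to either one, or drift into over-protection.
- Fallback: it sets out from 3 and comes back at 4, and moves the selection from a protection to a deprotection. 3 would be exhaustively protected (MOMCl, NaH, DMF, 0 °C → rt) to the tris-ether 1-[2,4,6-tris(methoxymethoxy)-3-methylphenyl]-2-methylpropan-1-one F2.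
- One MOM group would then be removed by mild chelation-assisted acetal cleavage (catalytic I2, MeOH, rt). The 2-OMOM group is buttressed by the 3-methyl and the acyl group and twisted out of conjugation, so it is the most basic and most strained acetal and should go first. The freed 2-OH then ties up the carbonyl and slows loss of the 6-OMOM group.

**3. Step 4.**
- Risk: recapture of the liberated C1 electrophile by the nucleophilic free ring carbon during acid cleavage, that is, premature methylene bridging of the monomer with itself.
- Fallback: it sets out from 3 and comes back at 6, and replaces acid-labile acetals by groups that leave under neutral reduction and release no C1 electrophile. 3 would be dibenzylated (BnBr 2.1 equiv, K2CO3, DMF) to 1-[4,6-bis(benzyloxy)-2-hydroxy-3-methylphenyl]-2-methylpropan-1-one F3.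
- F3 would be methylated (MeI, K2CO3, DMF) to 1-[4,6-bis(benzyloxy)-2-methoxy-3-methylphenyl]-2-methylpropan-1-one F4, and F4 hydrogenolysed (H2, Pd/C, EtOAc, rt) to 6.

**Further compounds**
F1 | step 9 | 1-[2,4-dihydroxy-6-methoxy-5-methyl-3-[(4-methylphenyl)sulfonylmethyl]phenyl]-2-methylpropan-1-one | CC(C)C(=O)c1c(OC)c(C)c(O)c(CS(=O)(=O)c2ccc(C)cc2)c1O
F2 | step 2 | 1-[2,4,6-tris(methoxymethoxy)-3-methylphenyl]-2-methylpropan-1-one | CC(C)C(=O)c1c(OCOC)c(C)c(OCOC)cc1OCOC
F3 | step 4 | 1-[4,6-bis(benzyloxy)-2-hydroxy-3-methylphenyl]-2-methylpropan-1-one | CC(C)C(=O)c1c(O)c(C)c(OCc2ccccc2)cc1OCc1ccccc1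
F4 | step 4 | 1-[4,6-bis(benzyloxy)-2-methoxy-3-methylphenyl]-2-methylpropan-1-one | CC(C)C(=O)c1c(OC)c(C)c(OCc2ccccc2)cc1OCc1ccccc1
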